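**Retrosynthetic overview**
1. The last bond made is C4'–OH. A catalyst-controlled hydroxylation of the planar dienol of a 4-acylcyclopent-2-enone sets 4'R, and nothing follows it.
2. The C2'–CH2–S unit comes from a three-component union of an ene-dione, formaldehyde and methyl (R)-3-sulfanyl-lactate (made from methyl (S)-glycidate).
3. The C12–C4' bond comes from the Weinreb amide of the drimane acid and a β-lithiated cyclopentenone ketal (made from cyclopentane-1,3-dione).
4. The drimane half comes from (+)-sclareolide by enzymatic C–H hydroxylation at C3, lactone aminolysis and exo-selective dehydration to the C8(17) methylene.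
5. No ring is built. The trans-decalin arrives with sclareolide and the five-membered ring with cyclopentanedione; only the lactone ring is opened.

Assumption: labdane numbering is used for the decalin half (C3 carbinol, C8(17) methylene, C9, C11, C12 = side-chain ketone) and primed numbers for the five-membered ring (C1' = ring C=O, C2' = carbon bearing CH2S, C4' = carbinol carbon); the SMILES reads 3S,5R,9S,10R,4'R and 2R in the lactate; the sense of induction of the catalyst in step 9 is assumed as written, and its mirror image is equally available.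

**Step 1**
Reactants: 1 (+)-sclareolide
Product: 2 3β-hydroxysclareolide (3S; equatorial OH beside the gem-dimethyl carbon)
Conditions: engineered P450BM3 variant (E. coli lysate, ca. 0.1 mol %), NADP+ (cat.), phosphite dehydrogenase, Na2HPO3, air, KPi pH 8.0, 25 °C
Reagents that add atoms: dioxygen, O=O
Why: Biocatalytic C–H hydroxylation (P450 hydrogen abstraction/oxygen rebound), known preparatively for this substrate; the pocket presents only the equatorial 3β-H to the haem and replaces it with retention, which sets C3 as S and leaves the four existing centres untouched.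

**Step 2**
Reactants: 2 3β-hydroxysclareolide
Product: 3 3β,8α-dihydroxy-13,14,15,16-tetranorlabdan-12-oic acid N-methoxy-N-methylamide
Conditions: MeNH(OMe)·HCl (5 equiv), AlMe3 (5 equiv), CH2Cl2, 0→23 °C; cold 0.5 M HCl work-up
Reagents that add atoms: N,O-dimethylhydroxylamine hydrochloride, CNOC.Cl
Why: Weinreb aminolysis of the lactone with the aluminium amide, driven by Al–O bond formation; only the acyl C–O bond breaks, so C8 and C9 keep their configuration.

**Step 3**
Reactants: 3 diol Weinreb amide
Product: 6 3β-(triethylsilyloxy)-13,14,15,16-tetranorlabd-8(17)-en-12-oic acid N-methoxy-N-methylamide, via 3-O-TES amide 4 (not isolated), via 8-chlorosulfite 5 (not isolated)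
Conditions: TESCl (1.15 equiv), pyridine (10 equiv), DMAP (5 mol %), CH2Cl2, 0→23 °C; then SOCl2 (2 equiv), −78 °C; aq NaHCO3
Reagents that add atoms: chlorotriethylsilane, CC[Si](Cl)(CC)CC
Why: Selective silylation of the secondary alcohol followed by E2 dehydration of the tertiary chlorosulfite; the equatorial 8α leaving group has an antiperiplanar hydrogen only on the C17 methyl group, so the exocyclic alkene predominates, and minor endocyclic isomers are removed on silica.

**Step 4**
Reactants: 7 cyclopentane-1,3-dione
Product: 8 3-bromocyclopent-2-en-1-one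
Conditions: Ph3PBr2 (1.1 equiv), Et3N (1.1 equiv), CH2Cl2, 0→23 °C
Reagents that add atoms: dibromotriphenylphosphorane, BrP(Br)(c1ccccc1)(c1ccccc1)c1ccccc1
Why: β-Halo enone synthesis from a 1,3-diketone; the enol oxygen is activated on phosphorus and replaced by bromide through addition–elimination.

**Step 5**
Reactants: 8 3-bromocyclopent-2-en-1-one
Product: 9 7-bromo-1,4-dioxaspiro[4.4]non-6-ene
Conditions: TMSOCH2CH2OTMS (1.5 equiv), TMSOTf (5 mol %), CH2Cl2, −78→−20 °C; pyridine quench
Reagents that add atoms: 1,2-bis(trimethylsilyloxy)ethane, C[Si](C)(C)OCCO[Si](C)(C)C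
Why: Noyori ketalisation under aprotic low-temperature conditions, which avoids C=C migration and vinylogous substitution of bromide; a migrated double bond would in any case feed the same dienolate in step 8.

**Step 6**
Reactants: 9 7-bromo-1,4-dioxaspiro[4.4]non-6-ene; 6 TES-protected 8(17)-ene Weinreb amide
Product: 12 3-[3β-hydroxy-13,14,15,16-tetranorlabd-8(17)-en-12-oyl]cyclopent-2-en-1-one (ene-dione), via vinyllithium 10 (not isolated), via ketal ketone 11 (not isolated)
Conditions: 9 (1.6 equiv), n-BuLi (1.5 equiv), THF, −78 °C; 6, −78→−20 °C; then 1 M aq HCl, THF, 23 °C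
Reagents that add atoms: water, O
Why: Bromine–lithium exchange followed by Nahm–Weinreb ketone synthesis; 10 is a β-acylvinyl anion equivalent that adds only once, the acidic quench removes ketal and TES ether in the same flask, and C9 is β to the new ketone so it cannot epimerise.

**Step 7**
Reactants: 13 methyl (S)-oxirane-2-carboxylate (methyl (S)-glycidate)
Product: 14 methyl (R)-3-(acetylsulfanyl)-2-hydroxypropanoate
Conditions: AcSH (1.1 equiv), Et3N (5 mol %), toluene, 0→23 °C
Reagents that add atoms: thioacetic acid, CC(=O)S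
Why: SN2 epoxide opening at the unsubstituted C3; the C2–O bond is not touched, so the centre is retained, and the descriptor changes from S to R only because CH2S outranks CO2Me.

**Step 8**
Reactants: 12 ene-dione; 14 methyl (R)-3-(acetylsulfanyl)-2-hydroxypropanoate
Product: 18 4'-deoxyalternarin A (2'-thiomethylated 4'-acylcyclopent-2'-enone; C4' enolisable and unassigned), via thiol 15 (not isolated), via 4-acylcyclopentenone tautomer 16 (not isolated), via methylene dienone 17 (not isolated)
Conditions: 14 (1.3 equiv), pyrrolidine (1.3 equiv), degassed MeOH, 0 °C; then 12, 37% aq CH2O (1.5 equiv), Et3N (1.5 equiv), DBU (10 mol %), 23→40 °C; pH 4 work-up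
Reagents that add atoms: formaldehyde, C=O
Why: Three-component thiomethylation (Mannich/Knoevenagel condensation then thia-Michael addition, the type used for α-thiomethylation of enones and cyclic 1,3-diones); base moves 12 into the strongly stabilised dienolate of 16, attack on CH2O at C2' is the only one that can end in loss of water (attack at C4' gives a quaternary carbinol that reverts), 15 then adds 1,6 to 17, and the lactate centre is untouched.

**Step 9**
Reactants: 18 4'-deoxyalternarin A
Product: 20 alternarin A, via aminoxy ketone 19 (not isolated)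
Conditions: (R)-TRIP (10 mol %), PhNO (2.5 equiv, added over 4 h), toluene, 0 °C, dark, N2
Reagents that add atoms: nitrosobenzene, O=Nc1ccccc1
Why: Proposed new method: chiral-phosphoric-acid-catalysed O-selective nitroso aldol reaction with in situ N–O cleavage, applied for the first time to a vinylogous β-diketone (a 4-acylcyclopent-2-enone); 18 enolises towards C12 (exocyclic C=C on a five-membered ring, push–pull with the enone), the catalyst P=O accepts the enol O–H while its P–OH protonates the nitroso nitrogen, so oxygen is delivered in a closed transition state to the adjacent C4' (C2', the other nucleophilic terminus, is fully substituted and out of reach of the bound electrophile), the 3,3'-aryl walls block one face of the planar dienol and set C4' as R under catalyst control (the nearest drimane centre, C9, is three bonds away), a second PhNO converts the O–NHPh group of 19 into OH with loss of azoxybenzene, and the sulfide, 1,1-disubstituted alkene, ester and free alcohols are inert to PhNO; the closest known reaction type is the Brønsted-acid-catalysed enantioselective α-hydroxylation of β-keto esters and β-diketones with nitrosoarenes.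

**Compound list**
1 | (+)-sclareolide, (3aR,5aS,9aS,9bR)-3a,6,6,9a-tetramethyldecahydronaphtho[2,1-b]furan-2-one | C[C@@]12CC[C@H]3C(C)(C)CCC[C@]3(C)[C@H]1CC(=O)O2 | starting material
2 | 3β-hydroxysclareolide (3S) | C[C@@]12CC[C@H]3C(C)(C)[C@@H](O)CC[C@]3(C)[C@H]1CC(=O)O2 | intermediate
3 | 3β,8α-dihydroxy-13,14,15,16-tetranorlabdan-12-oic acid N-methoxy-N-methylamide | C[C@@]1(O)CC[C@H]2C(C)(C)[C@@H](O)CC[C@]2(C)[C@H]1CC(=O)N(C)OC | intermediate
4 | 3β-triethylsilyl ether of 3 (8α-OH free) | C[C@@]1(O)CC[C@H]2C(C)(C)[C@@H](O[Si](CC)(CC)CC)CC[C@]2(C)[C@H]1CC(=O)N(C)OC | intermediate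
5 | 8α-chlorosulfite of 4 | C[C@@]1(OS(=O)Cl)CC[C@H]2C(C)(C)[C@@H](O[Si](CC)(CC)CC)CC[C@]2(C)[C@H]1CC(=O)N(C)OC | intermediate
6 | 3β-(triethylsilyloxy)-13,14,15,16-tetranorlabd-8(17)-en-12-oic acid N-methoxy-N-methylamide | C=C1CC[C@H]2C(C)(C)[C@@H](O[Si](CC)(CC)CC)CC[C@]2(C)[C@H]1CC(=O)N(C)OC | intermediate
7 | cyclopentane-1,3-dione | O=C1CCC(=O)C1 | starting material
8 | 3-bromocyclopent-2-en-1-one | O=C1C=C(Br)CC1 | intermediate
9 | 7-bromo-1,4-dioxaspiro[4.4]non-6-ene | BrC1=CC2(CC1)OCCO2 | intermediate
10 | 7-lithio-1,4-dioxaspiro[4.4]non-6-ene | [Li]C1=CC2(CC1)OCCO2 | intermediate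
11 | ethylene ketal and 3-O-TES ether of 12 | C=C1CC[C@H]2C(C)(C)[C@@H](O[Si](CC)(CC)CC)CC[C@]2(C)[C@H]1CC(=O)C1=CC2(CC1)OCCO2 | intermediate
12 | 3-[3β-hydroxy-13,14,15,16-tetranorlabd-8(17)-en-12-oyl]cyclopent-2-en-1-one | C=C1CC[C@H]2C(C)(C)[C@@H](O)CC[C@]2(C)[C@H]1CC(=O)C1=CC(=O)CC1 | intermediate
13 | methyl (S)-oxirane-2-carboxylate | COC(=O)[C@@H]1CO1 | starting material
14 | methyl (R)-3-(acetylsulfanyl)-2-hydroxypropanoate | CC(=O)SC[C@H](O)C(=O)OC | intermediate
15 | methyl (R)-2-hydroxy-3-sulfanylpropanoate | SC[C@H](O)C(=O)OC | intermediate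
16 | 4-acylcyclopent-2-en-1-one tautomer of 12 (present as its dienolate; C4' unassigned) | C=C1CC[C@H]2C(C)(C)[C@@H](O)CC[C@]2(C)[C@H]1CC(=O)C1C=CC(=O)C1 | intermediate
17 | 4-acyl-2-methylidenecyclopent-3-en-1-one (acyl as in 12) | C=C1CC[C@H]2C(C)(C)[C@@H](O)CC[C@]2(C)[C@H]1CC(=O)C1=CC(=C)C(=O)C1 | intermediate
18 | 4'-deoxyalternarin A (C4' enolisable, unassigned; lactate 2R) | C=C1CC[C@H]2C(C)(C)[C@@H](O)CC[C@]2(C)[C@H]1CC(=O)C1C=C(CSC[C@H](O)C(=O)OC)C(=O)C1 | intermediate
19 | 4'-O-(phenylamino)alternarin A (4'R) | C=C1CC[C@H]2C(C)(C)[C@@H](O)CC[C@]2(C)[C@H]1CC(=O)[C@]1(ONc2ccccc2)C=C(CSC[C@H](O)C(=O)OC)C(=O)C1 | intermediate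
20 | alternarin A (3S,5R,9S,10R,4'R; lactate 2R) | C=C1CC[C@H]2C(C)(C)[C@@H](O)CC[C@]2(C)[C@H]1CC(=O)[C@]1(O)C=C(CSC[C@H](O)C(=O)OC)C(=O)C1 | target

**Step count**
- Total: 9 steps.
- Longest linear sequence: 6 steps (1, 2, 3, 6, 8, 9, from sclareolide).

**Three steps most likely to fail**

**Step 9 (the proposed new hydroxylation).** The risks are attack at C2' or through nitrogen, and modest facial selectivity. The fallback sets out from 12 and comes back at 20. It oxidises before sulfur is present, using a stoichiometric chiral oxidant. Compound 12 is deprotonated with KHMDS (2.2 equiv, THF, −78 °C) and treated with an enantiopure (camphorylsulfonyl)oxaziridine (Davis enolate hydroxylation). This gives the (R)-4-acyl-4-hydroxycyclopent-2-enone F1, and any 4'-epimer is removed by chromatography. A Morita–Baylis–Hillman reaction with aqueous formaldehyde (imidazole or Bu3P) gives the 2'-hydroxymethyl enone F2. Selective acetylation of the primary allylic alcohol (AcCl, 2,4,6-collidine, −78 °C) gives the allylic acetate F3. Thiol 15, freed from 14 with pyrrolidine, then replaces acetate by addition–elimination (Et3N, CH2Cl2, 0 °C) to give 20.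

**Step 8 (three-component thiomethylation).** The risks are slow isomerisation of 12, parking of the thiol on the ene-dione, and methylene-bridged dimers. The fallback sets out from 12 and comes back at 18. It is a stepwise Mannich route with a preformed iminium salt. Compound 12 reacts with Eschenmoser's salt and Et3N in CH2Cl2 to give the isolable 2'-(dimethylaminomethyl) Mannich base F4. Warming this with thiol 15 (freed from 14 with pyrrolidine) in MeOH/AcOH exchanges the amine for the thiol by elimination–addition and gives 18.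

**Step 6 (lithiated ketal plus Weinreb amide, which also depends on the ketalisation of step 5).** The risks are poor access to 9, incomplete exchange, and slow hydrolysis of the acyl-substituted ketal. The fallback sets out from 6 together with 8 and comes back at 12, so step 5 is not needed. DIBAL-H (CH2Cl2, −78 °C) reduces 6 to the aldehyde F5. Nozaki–Hiyama–Kishi coupling with the unprotected bromo enone 8 (CrCl2, cat. NiCl2, DMF) gives the allylic alcohol F6 as C12 epimers. Dess–Martin periodinane gives the TES-protected ene-dione F7, and 1 M HCl in THF removes the silyl group to give 12.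

**Further compounds**
F1 | step 9 | (R)-4-[3β-hydroxy-13,14,15,16-tetranorlabd-8(17)-en-12-oyl]-4-hydroxycyclopent-2-en-1-one | C=C1CC[C@H]2C(C)(C)[C@@H](O)CC[C@]2(C)[C@H]1CC(=O)[C@]1(O)C=CC(=O)C1
F2 | step 9 | 2'-hydroxymethyl derivative of F1 | C=C1CC[C@H]2C(C)(C)[C@@H](O)CC[C@]2(C)[C@H]1CC(=O)[C@]1(O)C=C(CO)C(=O)C1
F3 | step 9 | 2'-acetoxymethyl derivative of F1 | C=C1CC[C@H]2C(C)(C)[C@@H](O)CC[C@]2(C)[C@H]1CC(=O)[C@]1(O)C=C(COC(C)=O)C(=O)C1
F4 | step 8 | 2'-(dimethylaminomethyl)-4'-acylcyclopent-2'-enone Mannich base (C4' unassigned) | C=C1CC[C@H]2C(C)(C)[C@@H](O)CC[C@]2(C)[C@H]1CC(=O)C1C=C(CN(C)C)C(=O)C1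
F5 | step 6 | 3β-(triethylsilyloxy)-13,14,15,16-tetranorlabd-8(17)-en-12-al | C=C1CC[C@H]2C(C)(C)[C@@H](O[Si](CC)(CC)CC)CC[C@]2(C)[C@H]1CC=O
F6 | step 6 | 3-[12-hydroxy-3β-(triethylsilyloxy)-13,14,15,16-tetranorlabd-8(17)-en-12-yl]cyclopent-2-en-1-one (C12 epimers) | C=C1CC[C@H]2C(C)(C)[C@@H](O[Si](CC)(CC)CC)CC[C@]2(C)[C@H]1CC(O)C1=CC(=O)CC1
F7 | step 6 | 3-O-TES ether of 12 | C=C1CC[C@H]2C(C)(C)[C@@H](O[Si](CC)(CC)CC)CC[C@]2(C)[C@H]1CC(=O)C1=CC(=O)CC1
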